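The runs are simulated with made-up constants; scatter was added.

Count the catalyst in millimolar hours, concentration times time. Two of the suspected steps are catalysed and the catalyst leaves each unchanged, so at one temperature those two steps in one flask can be read on another's clock.

the same everywhere: starting material 0.30 M
- zeta: protic impurity 0.15 M; catalyst 34 mM; temperature 20 °C; run made earlier
- oak: protic impurity 0.150 M; catalyst 17 mM; temperature 20 °C; time 4.0 h
- birch: protic impurity 0.150 M; catalyst 17 mM; temperature −30 °C; time 4.0 h
- larch: protic impurity 0.150 M; catalyst 17 mM; temperature −5 °C; time 4.0 h

zeta run (percent of the starting material charged)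

| time / min | target / % | starting material / % |
|---|---|---|
| 6.00 | 2.3 | 84.5 |
| 10.0 | 3.0 | 75.1 |
| 20.0 | 5.0 | 58.3 |
| 40.0 | 8.3 | 36.8 |
| 80.0 | 10.4 | 20.7 |

(standard deviation of a reading: 0.5 percentage points)

- the earlier runs were read with a standard deviation of 0.5 percentage points
- on the list of suspects stand: isomer of the product + catalyst <-> starting material + catalyst; starting material + protic impurity -> quenched substrate; target <-> isomer of the product; starting material + catalyst <-> target + catalyst
- the earlier runs do not show what temperature does; that part of a forecast is a guess
- no earlier run changes the charge of catalyst; that part of a forecast is a guess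

Let θ be the minutes of zeta holding the same concentration times time as a given flask; for oak θ is 120 min, later than zeta's last reading at 80.0 min. But the quench and the step between target and isomer need no catalyst, so θ does not clock them.

Zeta's first reading gives starting material a pseudo-first-order loss constant k of 0.0281 min⁻¹. Its last interval added 2.1 percentage points of target, and the remaining 40.0 min of θ start with less starting material, so I scale that gain by 0.562 and reckon oak at 11.6%. Scaling by catalyst is a guess, and so is my expectation that cold slows the clock, on which I name oak.

- the flask that comes out highest in amount of target, in percent of the starting material charged, or "all alike" when all lie within 1.5 percentage points (oak / birch / larch / all alike)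
- target at the end, in percent of the starting material charged, oak
- target at the end, in percent of the starting material charged, birch
- target at the end, in percent of the starting material charged, larch

The forecast, unlike my reckoning, gives larch, with 6.5% in oak, 1% in birch and 6.5% in larch: “Oak versus larch is nearly a coin toss; I lean larch.”

The flasks give 12.8% in oak, 0.158% in birch and 2.55% in larch, so oak is highest.

    isomer of the product + catalyst ⇌ starting material + catalyst, rate k1*[catalyst]*[isomer of the product] forward; the back reaction follows from the equilibrium constant (k = 0.00280 L mol⁻¹ s⁻¹, Ea = 56.0 kJ mol⁻¹)
    starting material + protic impurity → quenched substrate (k = 7.50 × 10⁻⁵ L mol⁻¹ s⁻¹, Ea = 64.0 kJ mol⁻¹)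
    target ⇌ isomer of the product (K = 3.40, k = 1.90 × 10⁻⁵ s⁻¹, Ea = 98.0 kJ mol⁻¹, ΔH = 0 kJ mol⁻¹)
    starting material + catalyst ⇌ target + catalyst, rate k4*[starting material]*[catalyst] forward; the back reaction follows from the equilibrium constant (K = 1.30, k = 0.00160 L mol⁻¹ s⁻¹, Ea = 65.0 kJ mol⁻¹, ΔH = −8.00 kJ mol⁻¹)
    (constants at 20 °C)

Birch holds the concentration times time of oak, a θ of 120 min as counted in the cold, but birch's forward step to target has a half-life of 71 d at 1.97 h, far longer than its 4.0 h. From birch to oak that step speeds up 240 times.

Birch's neighbour at −55 °C holds the same concentration times time, but the catalysed step from starting material to isomer, with activation energy 48.0 kJ mol⁻¹, is 872 times slower there than at 20 °C, so, counted at the pace of 20 °C, the neighbour's θ shrinks to 0.138 min, and k, which lumps together the whole loss of starting material in zeta, predicts a loss of 0.388%. The neighbour keeps 99.6% of its starting material, with 0.347% isomer and 0% target.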